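In the stirred vessel starting material meets partner, target appears within seconds, isomer of the product grows beside it, and both later fade while starting material returns. What counts here is the share, target over target plus isomer of the product, at the end of four recipes.

| flask | starting material | partner | second substrate | remark | time |
|---|---|---|---|---|---|
| beta | 0.091 M | 0.0955 M | 0.455 M | run made earlier |  |
| epsilon | 0.091 M | 0.0955 M | 0.23 M | run made earlier |  |
| alpha | 0.091 M | 0.0955 M | 0.34 M | run made earlier |  |
| gamma | 0.045 M | 0.0955 M | 0.455 M | run made earlier |  |
| Friday's | 0.091 M | 0.0955 M | 0.455 M (fed, over 1.5 min) | all else is in the flask from the start; the feed brings no volume worth counting | 4.0 min |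
| Tuesday's | 0.091 M | 0.0955 M | 0.455 M | everything together at the start | 4.0 min |
| Wednesday's | 0.091 M | 0.0955 M | 0.455 M (in portions, 2, over 1.5 min) | first portion at the start, last at 1.5 min | 4.0 min |
| Sunday's | 0.091 M | 0.0955 M (fed, over 1.5 min) | 0.455 M | all else is in the flask from the start; the feed brings no volume worth counting | 4.0 min |

- beta (time / min: target / %, isomer of the product / %, starting material / %): 0.333: 25.8, 4.3, 69.8; 0.500: 23.5, 5.1, 71.2; 0.667: 20.2, 5.5, 73.6; 1.00: 16.9, 5.7, 76.6; 1.50: 13.1, 4.8, 80.6; 2.50: 9.9, 3.6, 87.1; 4.00: 6.4, 1.9, 89.8
- epsilon (time / min: target / %, isomer of the product / %, starting material / %): 0.250: 27.6, 3.7, 67.5; 0.417: 26.4, 5.7, 68.6; 0.667: 22.7, 6.3, 71.0; 0.833: 21.0, 6.5, 72.6; 1.33: 17.4, 6.5, 76.6; 2.00: 13.8, 5.2, 81.2; 3.00: 10.6, 3.8, 85.6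
- alpha (time / min: target / %, isomer of the product / %, starting material / %): 0.250: 28.6, 3.1, 68.5; 0.417: 25.7, 4.8, 69.6; 0.667: 21.5, 5.5, 72.2; 0.833: 21.0, 6.7, 73.3; 1.33: 15.9, 5.6, 77.9; 2.00: 12.3, 4.0, 82.8; 3.00: 7.9, 3.0, 87.5
- gamma (time / min: target / %, isomer of the product / %, starting material / %): 0.250: 31.1, 4.7, 65.2; 0.833: 20.2, 6.4, 73.4; 1.33: 15.2, 6.1, 79.4; 2.50: 9.8, 2.5, 87.3; 3.00: 8.4, 2.7, 88.5

(scatter of a reading: 0.5 percentage points)

* the flask with the highest share of target in target plus isomer of the product ("all alike" if they lie within 1.5 percentage points) (Friday's / Tuesday's / Wednesday's / Sunday's / all alike)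
* share of target in target plus isomer of the product at the end, Friday's
* share of target in target plus isomer of the product at the end, Tuesday's
* share of target in target plus isomer of the product at the end, Wednesday's
* share of target in target plus isomer of the product at the end, Sunday's



Two chemists dispute this. The first says the share relaxes to a late value and forgets the recipe (thermodynamic control). The second says it tells the age of the target (kinetic control), so a flask dosed until 1.5 min should stand above Tuesday's, Sunday's highest. His numbers are from the beta run, which read 85.7% at 0.333 min and 73.3% at 2.50 min, a gap of 12 percentage points, wider than the margin.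

My own reckoning works with the fraction left of that gap. At 0.667 min the beta run read 78.6%, so the gap shrinks at a read rate of 2.56 /min, a half-life of 0.271 min. The last addition ends 2.50 min before sampling, which is longer than that half-life. The memory left, the fraction of the gap still open at sampling after the last addition, is therefore 0.166%. A gap as wide as the beta run's would shrink to 0.021 points, far below the margin. So I expect no separation, and each flask near the late reading of 73.3%.

The forecast takes the first side: all alike, with 75% for Friday's, 75% for Tuesday's, 75% for Wednesday's and 75% for Sunday's, on the ground that dosing leaves “several relaxation times” to settle. Its level stands above my reading; its verdict is the same.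

The simulation gives all alike: 72.9% for Friday's, 73.7% for Tuesday's, 73.0% for Wednesday's, 73.0% for Sunday's. The spread of 0.80 points lies inside the margin, and undosed Tuesday's stands highest. The second chemist keeps the end of Sunday's partner feed: at 1.50 min Sunday's flask holds target at 20.9% and isomer of the product at 5.22%, a share of 80.0%.

    starting material + partner ⇌ target (K = 7.96 /M, k = 2.77 /M/s)
    second substrate + partner ⇌ second product (K = 5.30 /M, k = 0.0239 /M/s)
    partner → decomposed reagent (k = 0.00956 /s)
    target ⇌ isomer of the product (K = 0.320, k = 0.0112 /s)

The neighbour of Friday's is charged with 0.11 M of second substrate, and its feed still ends at 1.5 min. The same reckoning therefore gives the same memory left, 0.166%, and a share near the late reading of 73.3%. That neighbour ends with target at 8.53% and isomer of the product at 3.17%, a share of 72.9%.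

The numbers in the tables are simulated with constants of no real substance, and the scatter is random.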